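Everything rests on cutting the C2–C3 bond of the central naphthol B. Its phenol ring (C1–C4, C4a, C8a) has the same shape as an isochromenylium (2-benzopyrylium) ring in which the ring oxygen replaces C2 and an arylmethyl carbon on C1 is the future C2. Aqueous base opens that cation to a keto aldehyde, which recloses by aldol condensation; one operation thus turns the oxygen heterocycle into the carbocyclic phenol ring, with naphthyl A on C2, naphthyl C on C4 and the peri methoxy on C8 already in place. The precursor is a 1-(arylmethyl)-4-aryl-8-methoxyisochromenylium tetrafluoroborate whose outer hydroxyls are benzyl ethers.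

Key step: step 11

Remark on the chemistry: B is the central naphthol, A the outer naphthol on B-C2, C the outer naphthol on B-C4. The target has no stereocentre, and its two biaryl axes (one small ortho substituent per ring) are taken as freely rotating. Racemic centres and E/Z mixtures in intermediates converge and are drawn without stereodescriptors. Rings A and C both come from one bromonaphthalene (4).

Step 1
Reactants: 1 naphthalene-1,8-diol
Product: 2 8-methoxynaphthalen-1-ol
Conditions: MeI (1.1 equiv), K2CO3, acetone, reflux
Reagents that add atoms: iodomethane, CI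
Why: Williamson O-methylation with one equivalent of MeI should stop at the monoether, because the remaining hydroxyl is held in a peri hydrogen bond to the new methoxy oxygen and is much less acidic and nucleophilic than the first.

Step 2
Reactants: 2 8-methoxynaphthalen-1-ol
Product: 3 2-bromo-8-methoxynaphthalen-1-ol
Conditions: NBS (1.0 equiv), i-Pr2NH (10 mol%), CH2Cl2, 0 °C
Reagents that add atoms: N-bromosuccinimide, O=C1CCC(=O)N1Br
Why: Amine-mediated ortho-selective electrophilic bromination of a naphthol, in which the N-bromoamine formed from NBS and i-Pr2NH is hydrogen-bonded to the OH and delivers bromine to C2 instead of the para carbon C4.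

Step 3
Reactants: 3 2-bromo-8-methoxynaphthalen-1-ol
Product: 4 1-(benzyloxy)-2-bromo-8-methoxynaphthalene
Conditions: BnBr, K2CO3, DMF, 60 °C
Reagents that add atoms: benzyl bromide, BrCc1ccccc1
Why: Williamson benzylation of the naphtholate; benzyl is chosen because it should survive organolithiums, HBF4 and aqueous base, it prevents acid-induced furan closure of this oxygen onto the later ketone, and it leaves by hydrogenolysis without touching the methyl ethers.

Step 4
Reactants: 4 1-(benzyloxy)-2-bromo-8-methoxynaphthalene, 5 2-bromo-3-methoxybenzaldehyde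
Product: 7 racemic [1-(benzyloxy)-8-methoxynaphthalen-2-yl](2-bromo-3-methoxyphenyl)methanol, via 2-naphthyllithium 6 (not isolated)
Conditions: n-BuLi (1.0 equiv), THF, −78 °C; then 5, −78 → −30 °C; H2O
Reagents that add atoms: none
Why: Bromine–lithium exchange at −78 °C is faster than metalation of the benzylic OCH2, and 1,2-addition of the aryllithium to the aldehyde is faster than exchange with the aryl bromide of 5; the new carbinol centre is racemic and is erased in step 5.

Step 5
Reactants: 7 racemic [1-(benzyloxy)-8-methoxynaphthalen-2-yl](2-bromo-3-methoxyphenyl)methanol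
Product: 8 [1-(benzyloxy)-8-methoxynaphthalen-2-yl](2-bromo-3-methoxyphenyl)methanone
Conditions: Dess–Martin periodinane, CH2Cl2, rt
Reagents that add atoms: none
Why: Dess–Martin oxidation of a doubly benzylic secondary alcohol to the diaryl ketone under neutral conditions that should leave the aryl bromide, the benzyl ether and the electron-rich naphthalene untouched.

Step 6
Reactants: 8 [1-(benzyloxy)-8-methoxynaphthalen-2-yl](2-bromo-3-methoxyphenyl)methanone
Product: 9 1-(benzyloxy)-2-[1-(2-bromo-3-methoxyphenyl)-2-methoxyethenyl]-8-methoxynaphthalene as an E/Z mixture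
Conditions: Ph3P(CH2OMe)Cl (2.5 equiv), KOt-Bu, THF, 0 → 40 °C
Reagents that add atoms: (methoxymethyl)triphenylphosphonium chloride, COC[P+](c1ccccc1)(c1ccccc1)c1ccccc1.[Cl-]
Why: Wittig methoxymethylenation of a non-enolisable diaryl ketone with the unstabilised ylide, used in excess because each aryl ring carries one ortho substituent; the E/Z ratio is irrelevant since this double bond becomes part of the aromatic cation.

Step 7
Reactants: 4 1-(benzyloxy)-2-bromo-8-methoxynaphthalene
Product: 10 ethyl 2-[1-(benzyloxy)-8-methoxynaphthalen-2-yl]acetate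
Conditions: BrZnCH2CO2Et (0.5 M in THF, 1.5 equiv), Pd(dba)2 (zerovalent palladium, 2 mol%), XPhos (4 mol%), THF, 60 °C
Reagents that add atoms: ethyl bromozincacetate (Reformatsky reagent), CCOC(=O)C[Zn]Br
Why: Negishi-type palladium-catalysed coupling of an aryl bromide with a Reformatsky zinc enolate (ester α-arylation under near-neutral conditions), with a bulky biarylphosphine to handle the electron-rich, ortho-benzyloxy bromide.

Step 8
Reactants: 10 ethyl 2-[1-(benzyloxy)-8-methoxynaphthalen-2-yl]acetate
Product: 11 2-[1-(benzyloxy)-8-methoxynaphthalen-2-yl]-N-methoxy-N-methylacetamide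
Conditions: MeNH(OMe)·HCl, i-PrMgCl, THF, −20 → 0 °C
Reagents that add atoms: N,O-dimethylhydroxylamine hydrochloride, CNOC.Cl
Why: Direct aminolysis of the ester by the chloromagnesium amide of N,O-dimethylhydroxylamine (Weinreb amide formation), which at low temperature should be faster than enolisation of the arylacetate.

Step 9
Reactants: 9 1-(benzyloxy)-2-[1-(2-bromo-3-methoxyphenyl)-2-methoxyethenyl]-8-methoxynaphthalene, 11 2-[1-(benzyloxy)-8-methoxynaphthalen-2-yl]-N-methoxy-N-methylacetamide
Product: 13 2-[1-(benzyloxy)-8-methoxynaphthalen-2-yl]-1-{2-[1-(1-(benzyloxy)-8-methoxynaphthalen-2-yl)-2-methoxyethenyl]-6-methoxyphenyl}ethan-1-one as an E/Z mixture, via lithiated enol ether 12 (not isolated)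
Conditions: n-BuLi (1.05 equiv), THF, −78 °C; then 11, −78 → 0 °C; H2O
Reagents that add atoms: none
Why: Bromine–lithium exchange followed by Weinreb ketone synthesis, in which the chelated tetrahedral adduct blocks over-addition and the enol ether and benzyl ethers are inert at −78 °C; addition has to outrun deprotonation of the benzylic α-CH2 of 11, and transmetalation of 12 to magnesium or cerium is the reserve at the level of conditions.

Step 10
Reactants: 13 2-[1-(benzyloxy)-8-methoxynaphthalen-2-yl]-1-{2-[1-(1-(benzyloxy)-8-methoxynaphthalen-2-yl)-2-methoxyethenyl]-6-methoxyphenyl}ethan-1-one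
Product: 14 4-[1-(benzyloxy)-8-methoxynaphthalen-2-yl]-1-{[1-(benzyloxy)-8-methoxynaphthalen-2-yl]methyl}-8-methoxyisochromenylium tetrafluoroborate
Conditions: HBF4·OEt2 (1.5 equiv), CH2Cl2, 0 °C; precipitation with Et2O
Reagents that add atoms: tetrafluoroboric acid (as its diethyl ether complex), [H+].F[B-](F)(F)F
Why: Acid-induced cyclisation of a masked 1,5-dicarbonyl compound to a 2-benzopyrylium salt: protonation of the enol ether gives an oxocarbenium ion that the ketone oxygen captures in a six-membered ring, loss of methanol aromatises the heterocycle, and the salt should precipitate before the benzyl ethers can be cleaved.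

Step 11
Reactants: 14 4-[1-(benzyloxy)-8-methoxynaphthalen-2-yl]-1-{[1-(benzyloxy)-8-methoxynaphthalen-2-yl]methyl}-8-methoxyisochromenylium tetrafluoroborate
Product: 16 2,4-bis[1-(benzyloxy)-8-methoxynaphthalen-2-yl]-8-methoxynaphthalen-1-ol, via keto aldehyde 15 (not isolated)
Conditions: 1 M aq NaOH (3 equiv), THF, argon, 0 → 50 °C; acidic work-up
Reagents that add atoms: sodium hydroxide, [Na+].[OH-] (its oxygen becomes the ketone and then the naphthol oxygen when the ring opens through the C1 hemiketal; the net change is loss of HBF4)
Why: Hydroxide should add to C1 of the cation, the position that keeps the benzo ring benzenoid, and the cyclic hemiketal opens to keto aldehyde 15 with an aryl ketone at B-C1 and a diarylacetaldehyde at B-C3/C4; the neutral anhydrobase formed by deprotonation of the arylmethyl group is only a reservoir that returns to the cation, and an adduct at C3 would open to the same keto aldehyde. The methylene between the ketone and ring A is doubly activated, enolises and attacks the aldehyde carbon to form the B-C2–B-C3 bond, after which loss of water and tautomerisation of the 4H-naphthalen-1-one give the naphtholate, an irreversible aromatisation that drains all preceding equilibria. The closest known reaction type is the base-induced recyclisation of 1-alkyl-2-benzopyrylium salts into 1-naphthols. The ring closes in the 6-(enolendo)-exo-trig mode, the same mode as the aldol step of a Robinson annulation. No stereocentre survives, because the carbinol centre and the C2 and C4 centres of the aldol are lost on dehydration and aromatisation. The step needs chemoselectivity for this one aldol: the only other enolisable carbon, the diarylacetaldehyde carbon, could reach the ketone only through a four-membered ring, amines are excluded so that no isoquinoline or naphthylamine can form, and oxygen is excluded to protect the aldehyde and the naphtholate.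

Step 12
Reactants: 16 2,4-bis[1-(benzyloxy)-8-methoxynaphthalen-2-yl]-8-methoxynaphthalen-1-ol
Product: 17 2,4-bis(1-hydroxy-8-methoxynaphthalen-2-yl)-8-methoxynaphthalen-1-ol (CNP0482979.0)
Conditions: H2 (1 atm), 10% Pd/C, EtOAc/MeOH, rt, work-up under argon
Reagents that add atoms: none
Why: Heterogeneous hydrogenolysis of the two aryl benzyl ethers over palladium at atmospheric pressure, conditions under which methyl ethers and naphthalene rings should not be reduced.

Compound list
1 | naphthalene-1,8-diol | Oc1cccc2cccc(O)c12 | starting material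
2 | 8-methoxynaphthalen-1-ol | COc1cccc2cccc(O)c12 | intermediate
3 | 2-bromo-8-methoxynaphthalen-1-ol | COc1cccc2ccc(Br)c(O)c12 | intermediate
4 | 1-(benzyloxy)-2-bromo-8-methoxynaphthalene | COc1cccc2ccc(Br)c(OCc3ccccc3)c12 | intermediate
5 | 2-bromo-3-methoxybenzaldehyde | COc1cccc(C=O)c1Br | starting material
6 | [1-(benzyloxy)-8-methoxynaphthalen-2-yl]lithium (formed in the flask) | COc1cccc2ccc([Li])c(OCc3ccccc3)c12 | intermediate
7 | [1-(benzyloxy)-8-methoxynaphthalen-2-yl](2-bromo-3-methoxyphenyl)methanol (racemic) | COc1cccc(C(O)c2ccc3cccc(OC)c3c2OCc4ccccc4)c1Br | intermediate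
8 | [1-(benzyloxy)-8-methoxynaphthalen-2-yl](2-bromo-3-methoxyphenyl)methanone | COc1cccc(C(=O)c2ccc3cccc(OC)c3c2OCc4ccccc4)c1Br | intermediate
9 | 1-(benzyloxy)-2-[1-(2-bromo-3-methoxyphenyl)-2-methoxyethenyl]-8-methoxynaphthalene (E/Z mixture) | COC=C(c1cccc(OC)c1Br)c2ccc3cccc(OC)c3c2OCc4ccccc4 | intermediate
10 | ethyl 2-[1-(benzyloxy)-8-methoxynaphthalen-2-yl]acetate | CCOC(=O)Cc1ccc2cccc(OC)c2c1OCc3ccccc3 | intermediate
11 | 2-[1-(benzyloxy)-8-methoxynaphthalen-2-yl]-N-methoxy-N-methylacetamide | CON(C)C(=O)Cc1ccc2cccc(OC)c2c1OCc3ccccc3 | intermediate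
12 | {2-[1-(1-(benzyloxy)-8-methoxynaphthalen-2-yl)-2-methoxyethenyl]-6-methoxyphenyl}lithium (E/Z mixture, formed in the flask) | COC=C(c1cccc(OC)c1[Li])c2ccc3cccc(OC)c3c2OCc4ccccc4 | intermediate
13 | 2-[1-(benzyloxy)-8-methoxynaphthalen-2-yl]-1-{2-[1-(1-(benzyloxy)-8-methoxynaphthalen-2-yl)-2-methoxyethenyl]-6-methoxyphenyl}ethan-1-one (E/Z mixture) | COC=C(c1cccc(OC)c1C(=O)Cc5ccc6cccc(OC)c6c5OCc7ccccc7)c2ccc3cccc(OC)c3c2OCc4ccccc4 | intermediate
14 | 4-[1-(benzyloxy)-8-methoxynaphthalen-2-yl]-1-{[1-(benzyloxy)-8-methoxynaphthalen-2-yl]methyl}-8-methoxyisochromenylium tetrafluoroborate | COc1cccc2c(-c3ccc4cccc(OC)c4c3OCc5ccccc5)c[o+]c(Cc6ccc7cccc(OC)c7c6OCc8ccccc8)c12.F[B-](F)(F)F | intermediate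
15 | 2-[1-(benzyloxy)-8-methoxynaphthalen-2-yl]-2-(2-{[1-(benzyloxy)-8-methoxynaphthalen-2-yl]acetyl}-3-methoxyphenyl)acetaldehyde (racemic, formed in the flask) | O=CC(c1cccc(OC)c1C(=O)Cc5ccc6cccc(OC)c6c5OCc7ccccc7)c2ccc3cccc(OC)c3c2OCc4ccccc4 | intermediate
16 | 2,4-bis[1-(benzyloxy)-8-methoxynaphthalen-2-yl]-8-methoxynaphthalen-1-ol | COc1cccc2c(-c3ccc4cccc(OC)c4c3OCc5ccccc5)cc(-c6ccc7cccc(OC)c7c6OCc8ccccc8)c(O)c12 | intermediate
17 | 2,4-bis(1-hydroxy-8-methoxynaphthalen-2-yl)-8-methoxynaphthalen-1-ol | COc1cccc2ccc(-c3cc(-c4ccc5cccc(OC)c5c4O)c4cccc(OC)c4c3O)c(O)c12 | target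

Total step count: 12. Longest linear sequence: 10 steps (steps 1–6 and 9–12, from 1).

Steps most likely to fail

Step 11. The cation may rest as its neutral anhydrobase and take up hydroxide too slowly, or the opened diarylacetaldehyde may lose its formyl group or be oxidised before the aldol closes. The fallback gives up the ring transformation and builds ring B from a preformed naphthalene by twofold cross-coupling. It sets out from 2 and 4. Compound 2 would be brominated twice (NBS, 2 equiv, MeCN) to 2,4-dibromo-8-methoxynaphthalen-1-ol F1 and benzylated (BnBr, K2CO3, DMF) to 1-(benzyloxy)-2,4-dibromo-8-methoxynaphthalene F2. Compound 4 would be converted through 6 (n-BuLi, then B(Oi-Pr)3, then aqueous acid) into [1-(benzyloxy)-8-methoxynaphthalen-2-yl]boronic acid F3. Double Suzuki–Miyaura coupling of F2 with two equivalents of F3 (Pd(OAc)2, SPhos, K3PO4, toluene/H2O, 90 °C) should give 1-(benzyloxy)-2,4-bis[1-(benzyloxy)-8-methoxynaphthalen-2-yl]-8-methoxynaphthalene F4. Hydrogenolysis of its three benzyl ethers (H2, 10% Pd/C) comes back to the route at 17.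

Step 9. The hindered aryllithium 12 may act as a base and remove a benzylic α-proton of amide 11 instead of adding to it, which would return debrominated enol ether and unchanged amide. The fallback makes the CH2–aryl bond by palladium catalysis instead of by acylation with the complete arylacetyl unit. It sets out from 9: bromine–lithium exchange and trapping with the far less acidic N-methoxy-N-methylacetamide should give 1-{2-[1-(1-(benzyloxy)-8-methoxynaphthalen-2-yl)-2-methoxyethenyl]-6-methoxyphenyl}ethan-1-one F5. Ketone α-arylation of F5 with bromide 4 (Pd(OAc)2, XPhos, NaOt-Bu, toluene, 80 °C) comes back to the route at 13.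

Step 2. Bromination may go para to the hydroxyl (C4) or run on to the dibromide, because the peri hydrogen bond weakens the ortho-directing contact with the amine. The fallback fixes the position by directed ortho-metalation. It sets out from 2: MOMCl and i-Pr2NEt should give 1-methoxy-8-(methoxymethoxy)naphthalene F6. Lithiation next to the MOM ether (n-BuLi, TMEDA, THF, 0 °C) and quenching with BrCF2CF2Br at −78 °C should give 2-bromo-8-methoxy-1-(methoxymethoxy)naphthalene F7. HCl in MeOH removes the MOM group and comes back to the route at 3.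

Further compounds
F1 | step 11 | 2,4-dibromo-8-methoxynaphthalen-1-ol | COc1cccc2c(Br)cc(Br)c(O)c12
F2 | step 11 | 1-(benzyloxy)-2,4-dibromo-8-methoxynaphthalene | COc1cccc2c(Br)cc(Br)c(OCc3ccccc3)c12
F3 | step 11 | [1-(benzyloxy)-8-methoxynaphthalen-2-yl]boronic acid | COc1cccc2ccc(B(O)O)c(OCc3ccccc3)c12
F4 | step 11 | 1-(benzyloxy)-2,4-bis[1-(benzyloxy)-8-methoxynaphthalen-2-yl]-8-methoxynaphthalene | COc1cccc2c(-c3ccc4cccc(OC)c4c3OCc5ccccc5)cc(-c6ccc7cccc(OC)c7c6OCc8ccccc8)c(OCc9ccccc9)c12
F5 | step 9 | 1-{2-[1-(1-(benzyloxy)-8-methoxynaphthalen-2-yl)-2-methoxyethenyl]-6-methoxyphenyl}ethan-1-one (E/Z mixture) | COC=C(c1cccc(OC)c1C(C)=O)c2ccc3cccc(OC)c3c2OCc4ccccc4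
F6 | step 2 | 1-methoxy-8-(methoxymethoxy)naphthalene | COCOc1cccc2cccc(OC)c12
F7 | step 2 | 2-bromo-8-methoxy-1-(methoxymethoxy)naphthalene | COCOc1c(Br)ccc2cccc(OC)c12
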